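**Strategy.** Lignan locants: C7–C9 lie in the half carrying syringyl ring C (later bearing units B and A), C7′–C9′ in the other. The core is traced back to a donor–acceptor cyclopropane C7–C8–C8′, made by enantioselective intramolecular cyclopropanation (fixes C8) and hydroxymethylated at C8′. Lewis acid heterolysis of bond C7–C8′ (syringyl donor on C7, lactone carbonyl C7′ on C8′) lets the C9′ hydroxyl capture the benzylic cation: the three-membered ring grows in one operation into the tetrahydrofuran C7–O–C9′–C8′–C8, aryl exo. Aryl addition and quinone methide closure give mono-protected (−)-syringaresinol; the guaiacylglycerol units follow by glycolate aldol reactions (threo) and Mitsunobu inversion at C7 (erythro).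

Key step: step 6

Remarks
- Letters: rings A, B and E are guaiacyl, rings C and D syringyl; units A, B and E are the glycerol chains whose C7 carries ring A, B or E. Target configuration: core 7R,8S,7′R,8′S; unit A erythro (7R,8S); unit B threo (7R,8R); unit E erythro (7S,8R).
- Assumption: Rh2(4S-MPPIM)4, dirhodium tetrakis[methyl (4S)-2-oxo-1-(3-phenylpropanoyl)imidazolidine-4-carboxylate], induces the same sense as with allyl diazoacetate, giving the (1R,5S) lactone; if the antipode forms, the 4R catalyst is used.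
- Assumption: both enantiomers of 4-benzyl-3-(chloroacetyl)oxazolidin-2-one are catalogue reagents (otherwise one N-acylation of the oxazolidinone with chloroacetyl chloride).
- Isoeugenol is drawn as the E isomer; its alkene geometry is irrelevant because the alkene is cleaved in step 22.
- Abbreviations in names: Xs = (S)-4-benzyl-2-oxooxazolidin-3-yl, Xr = its R enantiomer, TBS = tert-butyldimethylsilyl, TIPS = triisopropylsilyl.

**Route**

Step 1
Reactants: 1 sinapic acid
Product: 2 allyl (E)-3-[4-(allyloxy)-3,5-dimethoxyphenyl]prop-2-enoate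
Conditions: allyl bromide, K2CO3, DMF, 50 °C
Reagents that add atoms: allyl bromide C=CCBr
Why: Williamson etherification of the phenoxide and alkylation of the carboxylate mask both acidic sites in one operation.

Step 2
Reactants: 2 allyl (E)-3-[4-(allyloxy)-3,5-dimethoxyphenyl]prop-2-enoate
Product: 3 (E)-3-[4-(allyloxy)-3,5-dimethoxyphenyl]prop-2-en-1-ol
Conditions: i-Bu2AlH, CH2Cl2, −78 to 0 °C
Reagents that add atoms: none
Why: 1,2-Hydride reduction of the conjugated allyl ester should give the E allylic alcohol without touching either alkene.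

Step 3
Reactants: 3 (E)-3-[4-(allyloxy)-3,5-dimethoxyphenyl]prop-2-en-1-ol
Product: 5 (E)-3-[4-(allyloxy)-3,5-dimethoxyphenyl]allyl diazoacetate, via bromoacetate 4 (not isolated)
Conditions: BrCH2COBr, NaHCO3, MeCN, 0 °C; then TsNHNHTs, DBU, THF, 0 °C
Reagents that add atoms: bromoacetyl bromide BrCC(Br)=O; N,N′-ditosylhydrazine Cc1ccc(cc1)S(=O)(=O)NNS(=O)(=O)c1ccc(C)cc1
Why: O-acylation, then N-alkylation of the ditosylhydrazine by the bromoacetate and base-induced loss of two sulfinates, should give the diazoacetate under acid-free conditions that spare the ionisable cinnamyl ester.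

Step 4
Reactants: 5 (E)-3-[4-(allyloxy)-3,5-dimethoxyphenyl]allyl diazoacetate
Product: 6 (1R,5S,6S)-6-[4-(allyloxy)-3,5-dimethoxyphenyl]-3-oxabicyclo[3.1.0]hexan-2-one
Conditions: Rh2(4S-MPPIM)4 (1 mol %), CH2Cl2, 40 °C, slow addition of 5
Reagents that add atoms: none
Why: Intramolecular cyclopropanation by the chiral dirhodium carboxamidate carbenoid is stereospecific for the E alkene (aryl exo) and the ligand sphere selects the alkene face, which sets C8 together with C7 and C8′ of the cyclopropane.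

Step 5
Reactants: 6 (1R,5S,6S)-6-[4-(allyloxy)-3,5-dimethoxyphenyl]-3-oxabicyclo[3.1.0]hexan-2-one
Product: 7 (1R,5S,6R)-6-[4-(allyloxy)-3,5-dimethoxyphenyl]-1-(hydroxymethyl)-3-oxabicyclo[3.1.0]hexan-2-one
Conditions: LiN(i-Pr)2, THF, −78 °C (6 added to the base); CH2O (gas), −78 °C; AcOH
Reagents that add atoms: formaldehyde C=O
Why: Aldol addition of the bridgehead cyclopropyl lactone enolate to formaldehyde; the enolate is locked in the bicycle, so C8′ can only be substituted with retention and C7 and C8 are untouched.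

Step 6
Reactants: 7 (1R,5S,6R)-6-[4-(allyloxy)-3,5-dimethoxyphenyl]-1-(hydroxymethyl)-3-oxabicyclo[3.1.0]hexan-2-one
Product: 8 (3aS,4R,6aS)-4-[4-(allyloxy)-3,5-dimethoxyphenyl]tetrahydro-1H,3H-furo[3,4-c]furan-1-one (cis-fused, aryl exo)
Conditions: Sc(OTf)3 (10 mol %), CH2Cl2/(CF3)2CHOH 4:1, 0 °C to rt, stopped at full conversion
Reagents that add atoms: none
Why: Proposed new method: scandium coordination to the lactone carbonyl should heterolyse the cyclopropane bond C7–C8′, the only ring bond aligned with the carbonyl π* and the one weakened by the syringyl donor, to a benzylic cation/lactone enolate pair; the C9′ hydroxyl oxygen then closes the tetrahydrofuran C7–O–C9′–C8′–C8 by 5-exo-trig attack on the quinoid cation and the enolate is protonated, the closest known reactions being the Cloke–Wilson rearrangement, the acid-induced isomerisation of 2-arylcyclopropanecarboxylic acids to γ-lactones and the Lewis acid alcoholysis of aryl donor–acceptor cyclopropanes. C7 is set under substrate control: in the cation H8 eclipses the aryl plane (allylic 1,3-strain) and the tethered oxygen adds from the face of C8′, which places the aryl group trans to C9 (exo). C8′ is protonated to the only unstrained, cis-fused bicycle, and C8 is not involved, so the enantiopurity of the cyclopropane is carried through. The step needs cleavage of C7–C8′ in preference to C8–C8′ and kinetic exo closure; the first is secured by the aryl donor and the rigid lactone, the second by stopping before the new benzylic ether can ionise again.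

Step 7
Reactants: 8 (3aS,4R,6aS)-4-[4-(allyloxy)-3,5-dimethoxyphenyl]tetrahydro-1H,3H-furo[3,4-c]furan-1-one
Product: 9 (3aS,4R,6aS)-4-[4-(allyloxy)-3,5-dimethoxyphenyl]tetrahydro-1H,3H-furo[3,4-c]furan-1-ol (lactol, both C1 epimers)
Conditions: i-Bu2AlH (1.1 equiv), CH2Cl2, −78 °C
Reagents that add atoms: none
Why: Partial reduction of the γ-lactone stops at the tetrahedral aluminate and avoids a base-labile aryl ketone at C8′ in the next step; no ring stereocentre is touched.

Step 8
Reactants: 9 lactol of step 7; 10 4-bromo-2,6-dimethoxyphenol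
Product: 12 (−)-syringaresinol mono-allyl ether, 4-[(1R,3aS,4R,6aS)-4-(4-allyloxy-3,5-dimethoxyphenyl)tetrahydro-1H,3H-furo[3,4-c]furan-1-yl]-2,6-dimethoxyphenol, via triol 11 (not isolated)
Conditions: 10 (3 equiv), n-BuLi then t-BuLi, THF, −78 °C; 9, −78 to 0 °C; H2O; then PPTS (cat.), CH2Cl2, 0 °C
Reagents that add atoms: none
Why: Aryllithium addition (bromine–lithium exchange on the lithium phenoxide) to the hydroxy-aldehyde form of the lactol, then acid-catalysed cyclodehydration in which both carbinol epimers pass through one p-quinone methide that the C9 hydroxyl traps with the aryl group exo (kinetic control, as in oxidative lignan dimerisation), setting C7′ as R.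

Step 9
Reactants: 12 (−)-syringaresinol mono-allyl ether; 13 (S)-4-benzyl-3-(chloroacetyl)oxazolidin-2-one
Product: 14 ring D O-CH2C(=O)Xs ether of 12
Conditions: K2CO3, NaI (cat.), MeCN, 45 °C
Reagents that add atoms: none
Why: Williamson etherification of the syringyl phenoxide with the α-chloro imide, accelerated by halide exchange; the weak base should leave the imide and the benzylic ethers intact.

Step 10
Reactants: 15 vanillin
Product: 16 3-methoxy-4-(triisopropylsilyloxy)benzaldehyde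
Conditions: i-Pr3SiCl, imidazole, DMF, rt
Reagents that add atoms: chlorotriisopropylsilane CC(C)[Si](Cl)(C(C)C)C(C)C
Why: Silylation of the phenol gives a bulky aryl silyl ether expected to survive carbonate, boron triflate and borohydride.

Step 11
Reactants: 14 ring D glycolyl imide; 16 3-methoxy-4-(triisopropylsilyloxy)benzaldehyde
Product: 17 syn aldol adduct, ring D–O–CH[C(=O)Xs]–CH(OH)–ring E(OTIPS), acyl chain 2S,3R (threo)
Conditions: Bu2BOTf, i-Pr2NEt, CH2Cl2, −78 to 0 °C; 16, −78 to 0 °C; pH 7 buffer, MeOH, H2O2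
Reagents that add atoms: none
Why: Evans syn glycolate aldol: the Z boron enolate adds through a closed chair transition state on the face opposite the benzyl group of the auxiliary, which sets C8 (R after reduction) and C7 (R) of unit E.

Step 12
Reactants: 17 syn aldol adduct
Product: 18 C7-inverted 4-nitrobenzoate of 17, acyl chain 2S,3S
Conditions: PPh3, DIAD, 4-nitrobenzoic acid, THF, 0 °C to rt
Reagents that add atoms: 4-nitrobenzoic acid O=C(O)c1ccc(cc1)[N+](=O)[O-]
Why: Mitsunobu reaction: SN2 displacement of the oxyphosphonium by the carboxylate inverts the only free, benzylic carbinol C7 and converts the threo into the erythro series.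

Step 13
Reactants: 18 inverted 4-nitrobenzoate
Product: 19 erythro (7S,8R) diol of unit E on ring D of the mono-allyl core
Conditions: LiBH4, THF/MeOH, 0 °C to rt
Reagents that add atoms: none
Why: Reductive cleavage of the imide gives the C9 alcohol with release of the auxiliary, and the same hydride reduces off the activated nitrobenzoate without touching C7 or C8.

Step 14
Reactants: 19 erythro diol
Product: 20 bis-TBS ether of 19 (C7–OTBS, C9–OTBS)
Conditions: t-BuMe2SiOTf, 2,6-lutidine, CH2Cl2, −78 to 0 °C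
Reagents that add atoms: tert-butyldimethylsilyl triflate CC(C)(C)[Si](C)(C)OS(=O)(=O)C(F)(F)F
Why: Silylation of both hydroxyls with the silyl triflate and a hindered base protects the diol for the second boron aldol.

Step 15
Reactants: 20 bis-TBS ether
Product: 21 ring C phenol (allyl group removed from 20)
Conditions: Pd(PPh3)4 (5 mol %), morpholine, THF, rt
Reagents that add atoms: none
Why: Palladium-catalysed deallylation through a π-allyl complex captured by the amine frees the ring C phenol and should leave silyl ethers and benzylic ethers intact.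

Step 16
Reactants: 21 ring C phenol; 13 (S)-4-benzyl-3-(chloroacetyl)oxazolidin-2-one
Product: 22 ring C O-CH2C(=O)Xs ether of 21
Conditions: K2CO3, NaI (cat.), MeCN, 45 °C
Reagents that add atoms: none
Why: Williamson etherification of the second syringyl phenoxide; the S auxiliary later delivers the R configuration at C8 of unit B.

Step 17
Reactants: 23 (E)-isoeugenol; 24 (R)-4-benzyl-3-(chloroacetyl)oxazolidin-2-one
Product: 25 (R)-4-benzyl-3-{[2-methoxy-4-((E)-prop-1-enyl)phenoxy]acetyl}oxazolidin-2-one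
Conditions: K2CO3, NaI (cat.), MeCN, 45 °C
Reagents that add atoms: none
Why: Williamson etherification of the guaiacyl phenoxide; the propenyl group serves as a masked aldehyde for ring B.

Step 18
Reactants: 25 propenylphenoxyacetyl imide; 16 3-methoxy-4-(triisopropylsilyloxy)benzaldehyde
Product: 26 syn aldol adduct, ring B(propenyl)–O–CH[C(=O)Xr]–CH(OH)–ring A(OTIPS), acyl chain 2R,3S (threo)
Conditions: Bu2BOTf, i-Pr2NEt, CH2Cl2, −78 to 0 °C; 16, −78 to 0 °C; pH 7 buffer, MeOH, H2O2
Reagents that add atoms: none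
Why: Evans syn glycolate aldol with the R auxiliary gives the mirror-image threo adduct (7S,8S after reduction) through the same chair transition state.

Step 19
Reactants: 26 syn aldol adduct
Product: 27 C7-inverted 4-nitrobenzoate of 26, acyl chain 2R,3R
Conditions: PPh3, DIAD, 4-nitrobenzoic acid, THF, 0 °C to rt
Reagents that add atoms: 4-nitrobenzoic acid O=C(O)c1ccc(cc1)[N+](=O)[O-]
Why: Mitsunobu inversion (SN2) of the benzylic carbinol C7 gives the erythro series of unit A.

Step 20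
Reactants: 27 inverted 4-nitrobenzoate
Product: 28 erythro (7R,8S) diol, (1R,2S)-2-[2-methoxy-4-((E)-prop-1-enyl)phenoxy]-1-[3-methoxy-4-(triisopropylsilyloxy)phenyl]propane-1,3-diol
Conditions: LiBH4, THF/MeOH, 0 °C to rt
Reagents that add atoms: none
Why: LiBH4 cleaves the imide to the C9 alcohol with release of the auxiliary and reduces off the nitrobenzoate.

Step 21
Reactants: 28 erythro diol
Product: 29 bis-TBS ether of 28
Conditions: t-BuMe2SiOTf, 2,6-lutidine, CH2Cl2, −78 to 0 °C
Reagents that add atoms: tert-butyldimethylsilyl triflate CC(C)(C)[Si](C)(C)OS(=O)(=O)C(F)(F)F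
Why: Silylation of both hydroxyls protects unit A for ozonolysis and the final aldol.

Step 22
Reactants: 29 bis-TBS ether
Product: 30 ring B aldehyde, 4-{[(1R,2S)-1,3-bis(TBS-oxy)-1-(3-methoxy-4-TIPS-oxyphenyl)propan-2-yl]oxy}-3-methoxybenzaldehyde
Conditions: O3, CH2Cl2/MeOH, −78 °C; Me2S
Reagents that add atoms: ozone [O-][O+]=O
Why: Ozonolysis with reductive work-up unmasks the aryl aldehyde, the propenyl alkene being far more reactive towards ozone than the alkoxyarenes.

Step 23
Reactants: 22 ring C glycolyl imide; 30 ring B aldehyde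
Product: 31 syn aldol adduct, ring C–O–CH[C(=O)Xs]–CH(OH)–ring B, acyl chain 2S,3R (threo)
Conditions: Bu2BOTf, i-Pr2NEt, CH2Cl2, −78 to 0 °C; 30, −78 to 0 °C; pH 7 buffer, MeOH, H2O2
Reagents that add atoms: none
Why: Evans syn glycolate aldol sets C7 (R) and C8 (R after reduction) of unit B directly in the required threo relationship, the auxiliary overriding the remote stereocentres.

Step 24
Reactants: 31 syn aldol adduct
Product: 32 silyl-protected target (unit B diol free; four TBS ethers on units A and E, two aryl TIPS ethers)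
Conditions: LiBH4, THF/MeOH, 0 °C
Reagents that add atoms: none
Why: Reductive cleavage of the imide gives the C9 alcohol of unit B and returns the auxiliary.

Step 25
Reactants: 32 silyl-protected target
Product: 33 CNP0316493.1
Conditions: Bu4NF, AcOH, THF, 0 °C to rt
Reagents that add atoms: none
Why: Fluoride cleaves the four alkyl and two aryl silyl ethers in one operation, and the acetic acid buffer should prevent quinone methide formation from the liberated p-hydroxybenzylic phenoxides.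

**Compound list**

1 | sinapic acid | COc1cc(/C=C/C(O)=O)cc(OC)c1O | starting material
2 | allyl (E)-3-[4-(allyloxy)-3,5-dimethoxyphenyl]prop-2-enoate | COc1cc(/C=C/C(=O)OCC=C)cc(OC)c1OCC=C | intermediate
3 | (E)-3-[4-(allyloxy)-3,5-dimethoxyphenyl]prop-2-en-1-ol | COc1cc(/C=C/CO)cc(OC)c1OCC=C | intermediate
4 | (E)-3-[4-(allyloxy)-3,5-dimethoxyphenyl]allyl bromoacetate (not isolated) | COc1cc(/C=C/COC(=O)CBr)cc(OC)c1OCC=C | intermediate
5 | (E)-3-[4-(allyloxy)-3,5-dimethoxyphenyl]allyl diazoacetate | COc1cc(/C=C/COC(=O)C=[N+]=[N-])cc(OC)c1OCC=C | intermediate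
6 | (1R,5S,6S)-6-[4-(allyloxy)-3,5-dimethoxyphenyl]-3-oxabicyclo[3.1.0]hexan-2-one | O=C1OC[C@H]2[C@H](c3cc(OC)c(OCC=C)c(OC)c3)[C@@H]12 | intermediate
7 | (1R,5S,6R)-6-[4-(allyloxy)-3,5-dimethoxyphenyl]-1-(hydroxymethyl)-3-oxabicyclo[3.1.0]hexan-2-one | O=C1OC[C@H]2[C@H](c3cc(OC)c(OCC=C)c(OC)c3)[C@@]12CO | intermediate
8 | (3aS,4R,6aS)-4-[4-(allyloxy)-3,5-dimethoxyphenyl]tetrahydro-1H,3H-furo[3,4-c]furan-1-one | O=C1OC[C@@H]2[C@H]1CO[C@H]2c1cc(OC)c(OCC=C)c(OC)c1 | intermediate
9 | (3aS,4R,6aS)-4-[4-(allyloxy)-3,5-dimethoxyphenyl]tetrahydro-1H,3H-furo[3,4-c]furan-1-ol (C1 epimers) | OC1OC[C@@H]2[C@H]1CO[C@H]2c1cc(OC)c(OCC=C)c(OC)c1 | intermediate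
10 | 4-bromo-2,6-dimethoxyphenol | COc1cc(Br)cc(OC)c1O | starting material
11 | triol: 2,3-trans-3,4-cis tetrahydrofuran with 2-(4-allyloxy-3,5-dimethoxyphenyl), 3-hydroxymethyl and 4-[hydroxy(4-hydroxy-3,5-dimethoxyphenyl)methyl] groups, both carbinol epimers (not isolated) | OC(c1cc(OC)c(O)c(OC)c1)[C@@H]1CO[C@@H](c2cc(OC)c(OCC=C)c(OC)c2)[C@@H]1CO | intermediate
12 | (−)-syringaresinol mono-allyl ether (7R,8S,7′R,8′S; ring D phenol free) | C=CCOc1c(OC)cc(cc1OC)[C@@H]1OC[C@@H]2[C@H]1CO[C@H]2c1cc(OC)c(O)c(OC)c1 | intermediate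
13 | (S)-4-benzyl-3-(chloroacetyl)oxazolidin-2-one | ClCC(=O)N1[C@@H](Cc2ccccc2)COC1=O | starting material
14 | ring D O-CH2C(=O)Xs ether of 12 | C=CCOc1c(OC)cc(cc1OC)[C@@H]1OC[C@@H]2[C@H]1CO[C@H]2c1cc(OC)c(OCC(=O)N2[C@@H](Cc3ccccc3)COC2=O)c(OC)c1 | intermediate
15 | vanillin | COc1cc(C=O)ccc1O | starting material
16 | 3-methoxy-4-(triisopropylsilyloxy)benzaldehyde | COc1cc(C=O)ccc1O[Si](C(C)C)(C(C)C)C(C)C | intermediate
17 | syn aldol adduct on ring D, acyl chain 2S,3R | C=CCOc1c(OC)cc(cc1OC)[C@@H]1OC[C@@H]2[C@H]1CO[C@H]2c1cc(OC)c(O[C@H](C(=O)N2[C@@H](Cc3ccccc3)COC2=O)[C@H](O)c2ccc(O[Si](C(C)C)(C(C)C)C(C)C)c(OC)c2)c(OC)c1 | intermediate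
18 | C7-inverted 4-nitrobenzoate, acyl chain 2S,3S | C=CCOc1c(OC)cc(cc1OC)[C@@H]1OC[C@@H]2[C@H]1CO[C@H]2c1cc(OC)c(O[C@H](C(=O)N2[C@@H](Cc3ccccc3)COC2=O)[C@@H](OC(=O)c2ccc(cc2)[N+](=O)[O-])c2ccc(O[Si](C(C)C)(C(C)C)C(C)C)c(OC)c2)c(OC)c1 | intermediate
19 | erythro (7S,8R) diol of unit E on the mono-allyl core | C=CCOc1c(OC)cc(cc1OC)[C@@H]1OC[C@@H]2[C@H]1CO[C@H]2c1cc(OC)c(O[C@H](CO)[C@@H](O)c2ccc(O[Si](C(C)C)(C(C)C)C(C)C)c(OC)c2)c(OC)c1 | intermediate
20 | bis-TBS ether of 19 | C=CCOc1c(OC)cc(cc1OC)[C@@H]1OC[C@@H]2[C@H]1CO[C@H]2c1cc(OC)c(O[C@H](CO[Si](C)(C)C(C)(C)C)[C@@H](O[Si](C)(C)C(C)(C)C)c2ccc(O[Si](C(C)C)(C(C)C)C(C)C)c(OC)c2)c(OC)c1 | intermediate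
21 | ring C phenol (deallylated 20) | Oc1c(OC)cc(cc1OC)[C@@H]1OC[C@@H]2[C@H]1CO[C@H]2c1cc(OC)c(O[C@H](CO[Si](C)(C)C(C)(C)C)[C@@H](O[Si](C)(C)C(C)(C)C)c2ccc(O[Si](C(C)C)(C(C)C)C(C)C)c(OC)c2)c(OC)c1 | intermediate
22 | ring C O-CH2C(=O)Xs ether of 21 | O=C(COc1c(OC)cc(cc1OC)[C@@H]1OC[C@@H]2[C@H]1CO[C@H]2c1cc(OC)c(O[C@H](CO[Si](C)(C)C(C)(C)C)[C@@H](O[Si](C)(C)C(C)(C)C)c2ccc(O[Si](C(C)C)(C(C)C)C(C)C)c(OC)c2)c(OC)c1)N1[C@@H](Cc2ccccc2)COC1=O | intermediate
23 | (E)-isoeugenol | COc1cc(/C=C/C)ccc1O | starting material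
24 | (R)-4-benzyl-3-(chloroacetyl)oxazolidin-2-one | ClCC(=O)N1[C@H](Cc2ccccc2)COC1=O | starting material
25 | (R)-4-benzyl-3-{[2-methoxy-4-((E)-prop-1-enyl)phenoxy]acetyl}oxazolidin-2-one | COc1cc(/C=C/C)ccc1OCC(=O)N1[C@H](Cc2ccccc2)COC1=O | intermediate
26 | syn aldol adduct of 25 and 16, acyl chain 2R,3S | COc1cc([C@H](O)[C@H](C(=O)N2[C@H](Cc3ccccc3)COC2=O)Oc2ccc(/C=C/C)cc2OC)ccc1O[Si](C(C)C)(C(C)C)C(C)C | intermediate
27 | C7-inverted 4-nitrobenzoate of 26, acyl chain 2R,3R | COc1cc([C@@H](OC(=O)c2ccc(cc2)[N+](=O)[O-])[C@H](C(=O)N2[C@H](Cc3ccccc3)COC2=O)Oc2ccc(/C=C/C)cc2OC)ccc1O[Si](C(C)C)(C(C)C)C(C)C | intermediate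
28 | (1R,2S)-2-[2-methoxy-4-((E)-prop-1-enyl)phenoxy]-1-[3-methoxy-4-(triisopropylsilyloxy)phenyl]propane-1,3-diol | COc1cc([C@@H](O)[C@H](CO)Oc2ccc(/C=C/C)cc2OC)ccc1O[Si](C(C)C)(C(C)C)C(C)C | intermediate
29 | bis-TBS ether of 28 | COc1cc([C@@H](O[Si](C)(C)C(C)(C)C)[C@H](CO[Si](C)(C)C(C)(C)C)Oc2ccc(/C=C/C)cc2OC)ccc1O[Si](C(C)C)(C(C)C)C(C)C | intermediate
30 | ring B aldehyde carrying protected erythro (7R,8S) unit A | COc1cc([C@@H](O[Si](C)(C)C(C)(C)C)[C@H](CO[Si](C)(C)C(C)(C)C)Oc2ccc(C=O)cc2OC)ccc1O[Si](C(C)C)(C(C)C)C(C)C | intermediate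
31 | syn aldol adduct of 22 and 30, unit B acyl chain 2S,3R | COc1cc([C@@H](O[Si](C)(C)C(C)(C)C)[C@H](CO[Si](C)(C)C(C)(C)C)Oc2ccc([C@@H](O)[C@@H](C(=O)N6[C@@H](Cc7ccccc7)COC6=O)Oc3c(OC)cc([C@@H]4OC[C@@H]5[C@H]4CO[C@H]5c4cc(OC)c(O[C@H](CO[Si](C)(C)C(C)(C)C)[C@@H](O[Si](C)(C)C(C)(C)C)c5ccc(O[Si](C(C)C)(C(C)C)C(C)C)c(OC)c5)c(OC)c4)cc3OC)cc2OC)ccc1O[Si](C(C)C)(C(C)C)C(C)C | intermediate
32 | silyl-protected target with free threo (7R,8R) diol of unit B | COc1cc([C@@H](O[Si](C)(C)C(C)(C)C)[C@H](CO[Si](C)(C)C(C)(C)C)Oc2ccc([C@@H](O)[C@@H](CO)Oc3c(OC)cc([C@@H]4OC[C@@H]5[C@H]4CO[C@H]5c4cc(OC)c(O[C@H](CO[Si](C)(C)C(C)(C)C)[C@@H](O[Si](C)(C)C(C)(C)C)c5ccc(O[Si](C(C)C)(C(C)C)C(C)C)c(OC)c5)c(OC)c4)cc3OC)cc2OC)ccc1O[Si](C(C)C)(C(C)C)C(C)C | intermediate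
33 | CNP0316493.1 | COc1cc([C@@H](O)[C@H](CO)Oc2ccc([C@@H](O)[C@@H](CO)Oc3c(OC)cc([C@@H]4OC[C@@H]5[C@H]4CO[C@H]5c4cc(OC)c(O[C@H](CO)[C@@H](O)c5ccc(O)c(OC)c5)c(OC)c4)cc3OC)cc2OC)ccc1O | target

**Step count.** 25 steps in total. Longest linear sequence: 18 steps (steps 1–9, 11–16, 23–25).

**Steps most likely to fail**

Step 6 (proposed new method). The lactone may not polarise C7–C8′ enough on its own, so that the cation is lost by elimination of H8 or forcing conditions re-ionise the product and erode the exo selectivity. The fallback uses known chemistry and sets out from 7. Dess–Martin oxidation gives the aldehyde (1R,5S,6R)-6-[4-(allyloxy)-3,5-dimethoxyphenyl]-2-oxo-3-oxabicyclo[3.1.0]hexane-1-carbaldehyde F1. This doubly activated cyclopropane should undergo the Cloke–Wilson rearrangement with Sc(OTf)3 (cat.) in CH2Cl2 at 0 °C to the enol ether lactone (3aS,4R)-4-[4-(allyloxy)-3,5-dimethoxyphenyl]-3a,4-dihydro-1H,3H-furo[3,4-c]furan-1-one F2; the formyl oxygen is the only one that can reach C7. Conjugate reduction with [CuH(PPh3)]6, which spares the allyl ether, and protonation of the enolate to the cis-fused bicycle bring the route back at 8.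

Step 5. Lithiation of the strained bridgehead position may be slower than attack of the base or of the enolate on the lactone carbonyl, or the aldolate may revert on warming. The fallback sets out from 5. Vilsmeier formylation of the diazo carbon [(COCl)2, DMF; aqueous NaHCO3] gives (E)-3-[4-(allyloxy)-3,5-dimethoxyphenyl]allyl 2-diazo-3-oxopropanoate F3. Asymmetric intramolecular cyclopropanation with the chiral cobalt porphyrin Co(3,5-DitBu-ChenPhyrin), a method used for acceptor-substituted diazoacetates, gives the formyl lactone F1 already met above. NaBH4 in MeOH at −40 °C reduces only the aldehyde and returns the route at 7.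

Step 12. The activated β-hydroxy imide may eliminate towards the α-aryloxy cinnamoyl imide, or the electron-rich benzylic oxyphosphonium may ionise and give partial retention. The fallback sets out from 17 and sets C7 by reduction instead of substitution. LiBH4 gives the threo (7R,8R) diol F4; TBSCl/imidazole silylates the primary hydroxyl to F5; Dess–Martin oxidation gives the α-aryloxy ketone F6. Chelation-controlled reduction with Zn(BH4)2 in Et2O at −20 °C should give the erythro (7S,8R) alcohol F7, and t-BuMe2SiOTf/2,6-lutidine returns the route at 20.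

**Further compounds**

F1 | step 6 | (1R,5S,6R)-6-[4-(allyloxy)-3,5-dimethoxyphenyl]-2-oxo-3-oxabicyclo[3.1.0]hexane-1-carbaldehyde | O=C1OC[C@H]2[C@H](c3cc(OC)c(OCC=C)c(OC)c3)[C@@]12C=O
F2 | step 6 | (3aS,4R)-4-[4-(allyloxy)-3,5-dimethoxyphenyl]-3a,4-dihydro-1H,3H-furo[3,4-c]furan-1-one | O=C1OC[C@@H]2C1=CO[C@H]2c1cc(OC)c(OCC=C)c(OC)c1
F3 | step 5 | (E)-3-[4-(allyloxy)-3,5-dimethoxyphenyl]allyl 2-diazo-3-oxopropanoate | COc1cc(/C=C/COC(=O)C(C=O)=[N+]=[N-])cc(OC)c1OCC=C
F4 | step 12 | threo (7R,8R) diol of unit E on the mono-allyl core | C=CCOc1c(OC)cc(cc1OC)[C@@H]1OC[C@@H]2[C@H]1CO[C@H]2c1cc(OC)c(O[C@H](CO)[C@H](O)c2ccc(O[Si](C(C)C)(C(C)C)C(C)C)c(OC)c2)c(OC)c1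
F5 | step 12 | C9 TBS ether of F4 | C=CCOc1c(OC)cc(cc1OC)[C@@H]1OC[C@@H]2[C@H]1CO[C@H]2c1cc(OC)c(O[C@H](CO[Si](C)(C)C(C)(C)C)[C@H](O)c2ccc(O[Si](C(C)C)(C(C)C)C(C)C)c(OC)c2)c(OC)c1
F6 | step 12 | C7 ketone of F5 (8R) | C=CCOc1c(OC)cc(cc1OC)[C@@H]1OC[C@@H]2[C@H]1CO[C@H]2c1cc(OC)c(O[C@H](CO[Si](C)(C)C(C)(C)C)C(=O)c2ccc(O[Si](C(C)C)(C(C)C)C(C)C)c(OC)c2)c(OC)c1
F7 | step 12 | erythro (7S,8R) C7 alcohol with C9 TBS ether | C=CCOc1c(OC)cc(cc1OC)[C@@H]1OC[C@@H]2[C@H]1CO[C@H]2c1cc(OC)c(O[C@H](CO[Si](C)(C)C(C)(C)C)[C@@H](O)c2ccc(O[Si](C(C)C)(C(C)C)C(C)C)c(OC)c2)c(OC)c1
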